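**Plan**
- Cuts: the aryl–vinyl bond at C4 of ring A (Heck); the three C3–aryl bonds (ring A C3–aryl, ring B C3–C4 of ring C, ring C C3–aryl; decarboxylative arylation of C3 acids); in each ring the C3–C3a bond (flavanone ring contraction); the three C2–aryl bonds (aryl addition to chromones).
- Enabling feature: the terminal ring C (O1, C2 carrying 4-hydroxyphenyl, C3, benzo ring C3a–C7a with oxygen on C6 and the carbon substituent on C4) is a 5-bromo-7-methoxyflavanone short of one ring atom. Moving C4a from C4 to C3 makes C3–C3a, leaves O1–C2(aryl) untouched and turns C4 into a carboxyl handle on C3. Rings B and A show the same pattern.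
- Forward order: ring C (chromone, flavanone, contraction, C3 arylation); ring B likewise from 6-chlorochromone; union C3(ring B)–C4(ring C); ring A built on C5 of ring B by the same three operations; phenols unmasked; stilbene last.
- Stereochemistry: each C2 (R) from Rh-catalysed asymmetric aryl addition to a chromone; each C3 (R, trans) from the contraction and then from radical arylation anti to the C2 aryl group; the E-alkene from the Heck step.

Key step: step 5

**Assumptions and conventions**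
- The (R)-configured electron-poor biaryl bisphosphine on Rh(I) is taken to deliver the aryl group to the chromone face that gives the (2R)-flavanone; if the sense is the opposite, the (S)-ligand is used with no other change.
- The C5 position of the flavanones for rings C and A is carried as bromine, so one atom serves for metalation (ring C) and for the Heck reaction (ring A).
- In names, BC is the (2R,3R)-3-[(2R,3R)-3-(3,5-dimethoxyphenyl)-6-methoxy-2-(4-methoxyphenyl)-2,3-dihydro-1-benzofuran-4-yl]-2-(4-methoxyphenyl)-2,3-dihydro-1-benzofuran-5-yl group.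
- Conditions and equivalents are proposals.

**Route**

Step 1
Reactants: 1 1-bromo-3,5-dimethoxybenzene
Product: 2 1-(2-bromo-4,6-dimethoxyphenyl)ethan-1-one
Conditions: AcCl (1.1 equiv), AlCl3 (1.2 equiv), CH2Cl2, 0 °C
Reagents that add atoms: acetyl chloride, CC(=O)Cl
Why: Friedel–Crafts acylation; the position between Br and OMe is para to the second methoxy group and less crowded than the one flanked by two methoxy groups, so the 2-bromo-4,6-dimethoxy ketone should predominate.

Step 2
Reactants: 2 1-(2-bromo-4,6-dimethoxyphenyl)ethan-1-one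
Product: 3 1-(2-bromo-6-hydroxy-4-methoxyphenyl)ethan-1-one
Conditions: BCl3 (1.2 equiv), CH2Cl2, −78 → 0 °C; aqueous work-up
Reagents that add atoms: none
Why: Chelation-directed ether cleavage; BCl3 bound to the carbonyl oxygen should cleave only the ortho methoxy group and leave the para one.

Step 3
Reactants: 3 1-(2-bromo-6-hydroxy-4-methoxyphenyl)ethan-1-one
Product: 5 5-bromo-7-methoxy-4H-chromen-4-one, via enaminone 4 (not isolated)
Conditions: Me2NCH(OMe)2, toluene, 100 °C; then conc. HCl, CH2Cl2, 40 °C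
Reagents that add atoms: N,N-dimethylformamide dimethyl acetal, COC(OC)N(C)C
Why: Enaminone chromone synthesis; condensation at the acetyl methyl group, then acid-promoted conjugate addition of the phenol and loss of dimethylamine.

Step 4
Reactants: 5 5-bromo-7-methoxy-4H-chromen-4-one; 6 (4-methoxyphenyl)boronic acid
Product: 7 (2R)-5-bromo-7-methoxy-2-(4-methoxyphenyl)chroman-4-one
Conditions: [Rh(OH)((R)-MeO-F12-BIPHEP)]2 (1.5 mol%), 6 (1.5 equiv), toluene/H2O 10:1, 40 °C
Reagents that add atoms: none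
Why: Rh-catalysed asymmetric conjugate addition of an arylboronic acid (Hayashi–Miyaura reaction) to the chromone; the ligand dictates the face of aryl–Rh insertion into C2=C3 and so sets C2 as R, the near-neutral medium should avoid retro-oxa-Michael racemisation, and Rh(I) should leave the aryl bromide alone.

Step 5
Reactants: 7 (2R)-5-bromo-7-methoxy-2-(4-methoxyphenyl)chroman-4-one
Product: 9 methyl (2R,3R)-4-bromo-6-methoxy-2-(4-methoxyphenyl)-2,3-dihydro-1-benzofuran-3-carboxylate (trans), via enol ether 8 (not isolated)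
Conditions: HC(OMe)3, conc. H2SO4 (1.5 equiv), 0 °C → rt; then PhI(OAc)2 (1.2 equiv), 0 °C → rt
Reagents that add atoms: trimethyl orthoformate, COC(OC)OC
Why: Acid and orthoformate turn the C4 ketone into enol ether 8, which attacks the iodine(III) reagent at C3 anti to the C2 aryl group; with iodine equatorial the C4–C4a ring bond lies antiperiplanar to C3–I, so the benzo carbon C4a shifts from C4 to C3 as iodobenzene leaves and the dimethoxycarbenium ion collapses to the methyl ester. This is the known hypervalent-iodine oxidative 1,2-aryl shift of aryl ketones in its flavanone ring-contraction form. The five-membered ring O1–C2–C3–C3a–C7a is not closed by a cyclisation: the C3–C3a bond forms through a bridged phenonium-like transition state while C4 is extruded as the exocyclic carboxyl carbon. C2 is untouched and stays R; the new C3 centre is set trans by the invertive anti-periplanar shift steered by the C2 aryl group, and any cis ester should converge on trans by acid-mediated enolisation. The benzo ring must migrate faster than the C2 anisyl group (which would lead to an isoflavone) and faster than acid opening to the chalcone; the diequatorial iodonium conformer aligns only the ring bond, the 7-methoxy group para to C4a raises its migratory aptitude, and the water-free orthoformate medium keeps the pyran ring closed.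

Step 6
Reactants: 9 methyl (2R,3R)-4-bromo-6-methoxy-2-(4-methoxyphenyl)-2,3-dihydro-1-benzofuran-3-carboxylate
Product: 10 (2R,3R)-4-bromo-6-methoxy-2-(4-methoxyphenyl)-2,3-dihydro-1-benzofuran-3-carboxylic acid
Conditions: LiOH·H2O (3 equiv), THF/MeOH/H2O, 0 °C → rt; then 1 M HCl
Reagents that add atoms: lithium hydroxide, [Li+].[OH-]
Why: Saponification; hydroxide should attack the ester carbonyl faster than C3 is deprotonated, and ring opening of any enolate would be the reverse of a 5-endo-trig closure, so C2 should be safe (C3 is reset in step 8).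

Step 7
Reactants: 1 1-bromo-3,5-dimethoxybenzene
Product: 12 (3,5-dimethoxyphenyl)zinc chloride (THF solution), via Grignard reagent 11 (not isolated)
Conditions: Mg turnings, LiCl, THF, rt; then ZnCl2 (1.0 equiv), 0 °C → rt
Reagents that add atoms: zinc chloride, Cl[Zn]Cl
Why: Magnesium insertion followed by Mg-to-Zn transmetalation gives a titratable arylzinc solution for steps 8 and 18.

Step 8
Reactants: 10 (2R,3R)-4-bromo-6-methoxy-2-(4-methoxyphenyl)-2,3-dihydro-1-benzofuran-3-carboxylic acid; 12 (3,5-dimethoxyphenyl)zinc chloride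
Product: 14 (2R,3R)-4-bromo-3-(3,5-dimethoxyphenyl)-6-methoxy-2-(4-methoxyphenyl)-2,3-dihydro-1-benzofuran, via N-acyloxyphthalimide 13 (not isolated)
Conditions: N-hydroxyphthalimide, DIC, DMAP (cat.), CH2Cl2, rt; filter, concentrate; then Fe(acac)3 (20 mol%), dppBz (24 mol%), 12 (3 equiv), THF/toluene, rt
Reagents that add atoms: none
Why: Iron-catalysed decarboxylative Negishi-type arylation of a redox-active ester; electron transfer to 13 releases CO2 and a planar benzylic C3 radical, which the aryl–iron species should capture anti to the C2 aryl group to give the trans (3R) product, and the iron–bisphosphine catalyst is not expected to insert into the hindered C4–Br bond.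

Step 9
Reactants: 15 6-chloro-4H-chromen-4-one; 6 (4-methoxyphenyl)boronic acid
Product: 16 (2R)-6-chloro-2-(4-methoxyphenyl)chroman-4-one
Conditions: [Rh(OH)((R)-MeO-F12-BIPHEP)]2 (1.5 mol%), 6 (1.5 equiv), toluene/H2O 10:1, 40 °C
Reagents that add atoms: none
Why: Hayashi–Miyaura conjugate addition as in step 4; the catalyst sets C2 as R and the aryl chloride is inert to Rh(I).

Step 10
Reactants: 16 (2R)-6-chloro-2-(4-methoxyphenyl)chroman-4-one
Product: 18 methyl (2R,3R)-5-chloro-2-(4-methoxyphenyl)-2,3-dihydro-1-benzofuran-3-carboxylate, via enol ether 17 (not isolated)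
Conditions: HC(OMe)3, conc. H2SO4 (1.5 equiv), 0 °C → rt; then PhI(OAc)2 (1.2 equiv), rt
Reagents that add atoms: trimethyl orthoformate, COC(OC)OC
Why: The same oxidative 1,2-aryl shift ring contraction as in step 5; C4a moves from C4 to C3, the 6-chloro group becomes the 5-chloro group of the dihydrobenzofuran and the ester should emerge trans to the C2 aryl group.

Step 11
Reactants: 18 methyl (2R,3R)-5-chloro-2-(4-methoxyphenyl)-2,3-dihydro-1-benzofuran-3-carboxylate
Product: 19 (2R,3R)-5-chloro-2-(4-methoxyphenyl)-2,3-dihydro-1-benzofuran-3-carboxylic acid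
Conditions: LiOH·H2O (3 equiv), THF/MeOH/H2O, 0 °C → rt; then 1 M HCl
Reagents that add atoms: lithium hydroxide, [Li+].[OH-]
Why: Saponification under the conditions of step 6, for the same reasons.

Step 12
Reactants: 19 (2R,3R)-5-chloro-2-(4-methoxyphenyl)-2,3-dihydro-1-benzofuran-3-carboxylic acid
Product: 20 1,3-dioxoisoindolin-2-yl (2R,3R)-5-chloro-2-(4-methoxyphenyl)-2,3-dihydro-1-benzofuran-3-carboxylate
Conditions: N-hydroxyphthalimide (1.1 equiv), DIC (1.1 equiv), DMAP (cat.), CH2Cl2, rt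
Reagents that add atoms: N-hydroxyphthalimide, O=C1c2ccccc2C(=O)N1O
Why: Carbodiimide (Steglich-type) esterification gives the redox-active ester as an isolable solid for the fragment union.

Step 13
Reactants: 14 (2R,3R)-4-bromo-3-(3,5-dimethoxyphenyl)-6-methoxy-2-(4-methoxyphenyl)-2,3-dihydro-1-benzofuran; 20 1,3-dioxoisoindolin-2-yl (2R,3R)-5-chloro-2-(4-methoxyphenyl)-2,3-dihydro-1-benzofuran-3-carboxylate
Product: 23 (2R,3R)-4-[(2R,3R)-5-chloro-2-(4-methoxyphenyl)-2,3-dihydro-1-benzofuran-3-yl]-3-(3,5-dimethoxyphenyl)-6-methoxy-2-(4-methoxyphenyl)-2,3-dihydro-1-benzofuran, via aryllithium 21 (not isolated), via arylzinc chloride 22 (not isolated)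
Conditions: 14 (1.8 equiv), t-BuLi (3.6 equiv), THF, −78 °C; ZnCl2, −78 °C → rt; then 20 (1.0 equiv), Fe(acac)3 (20 mol%), dppBz (24 mol%), THF/toluene, rt
Reagents that add atoms: none
Why: Br/Li exchange, transmetalation to zinc and iron-catalysed decarboxylative Negishi-type coupling; the planar C3 radical of ring B should be arylated anti to its C2 anisyl group, setting C3 of ring B as R, while the aryl chloride stays inert under iron catalysis.

Step 14
Reactants: 23 the chloride from step 13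
Product: 24 BC-boronic acid
Conditions: XPhos Pd G2 (2 mol%), XPhos (4 mol%), B2(OH)4 (3 equiv), KOAc (3 equiv), EtOH, 80 °C
Reagents that add atoms: tetrahydroxydiboron, OB(O)B(O)O
Why: Miyaura-type Pd-catalysed borylation of an electron-rich aryl chloride with tetrahydroxydiboron gives the boronic acid directly; no other halide is present at this stage.

Step 15
Reactants: 24 BC-boronic acid; 5 5-bromo-7-methoxy-4H-chromen-4-one
Product: 25 (2R)-5-bromo-7-methoxy-2-BC-chroman-4-one
Conditions: [Rh(OH)((R)-MeO-F12-BIPHEP)]2 (3 mol%), 5 (1.5 equiv), toluene/H2O 10:1, 50 °C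
Reagents that add atoms: none
Why: Hayashi–Miyaura conjugate addition as in step 4; the new C2 (ring A) is set as R by the catalyst, the existing centres lying remote from the reacting carbon, para across ring B.

Step 16
Reactants: 25 (2R)-5-bromo-7-methoxy-2-BC-chroman-4-one
Product: 27 methyl (2R,3R)-4-bromo-6-methoxy-2-BC-2,3-dihydro-1-benzofuran-3-carboxylate, via enol ether 26 (not isolated)
Conditions: HC(OMe)3/CH2Cl2, conc. H2SO4 (1.5 equiv), 0 °C; then PhI(OAc)2 (1.1 equiv), 0 °C
Reagents that add atoms: trimethyl orthoformate, COC(OC)OC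
Why: The oxidative 1,2-aryl shift ring contraction of step 5 applied to ring A; the enol ether is formed first and oxidised cold so that the iodine(III) reagent meets the most nucleophilic π-system before the dimethoxylated rings, and the ester should again emerge trans to the C2 aryl group.

Step 17
Reactants: 27 methyl (2R,3R)-4-bromo-6-methoxy-2-BC-2,3-dihydro-1-benzofuran-3-carboxylate
Product: 28 (2R,3R)-4-bromo-6-methoxy-2-BC-2,3-dihydro-1-benzofuran-3-carboxylic acid
Conditions: LiOH·H2O (3 equiv), THF/MeOH/H2O, 0 °C → rt; then 1 M HCl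
Reagents that add atoms: lithium hydroxide, [Li+].[OH-]
Why: Saponification under the conditions of step 6, for the same reasons.

Step 18
Reactants: 28 (2R,3R)-4-bromo-6-methoxy-2-BC-2,3-dihydro-1-benzofuran-3-carboxylic acid; 12 (3,5-dimethoxyphenyl)zinc chloride
Product: 30 (2R,3R)-4-bromo-3-(3,5-dimethoxyphenyl)-6-methoxy-2-BC-2,3-dihydro-1-benzofuran, via N-acyloxyphthalimide 29 (not isolated)
Conditions: N-hydroxyphthalimide, DIC, DMAP (cat.), CH2Cl2, rt; filter, concentrate; then Fe(acac)3 (20 mol%), dppBz (24 mol%), 12 (3 equiv), THF/toluene, rt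
Reagents that add atoms: none
Why: Iron-catalysed decarboxylative Negishi-type arylation as in step 8; the planar C3 radical of ring A should be arylated anti to the large C2 aryl group, giving the trans (3R) centre.

Step 19
Reactants: 30 (2R,3R)-4-bromo-3-(3,5-dimethoxyphenyl)-6-methoxy-2-BC-2,3-dihydro-1-benzofuran
Product: 31 (2R,3R)-4-bromo-3-(3,5-dihydroxyphenyl)-2-{(2R,3R)-3-[(2R,3R)-3-(3,5-dihydroxyphenyl)-6-hydroxy-2-(4-hydroxyphenyl)-2,3-dihydro-1-benzofuran-4-yl]-2-(4-hydroxyphenyl)-2,3-dihydro-1-benzofuran-5-yl}-2,3-dihydro-1-benzofuran-6-ol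
Conditions: BBr3 (20 equiv), CH2Cl2, −78 °C → rt; MeOH then aq. NaHCO3 at −78 °C
Reagents that add atoms: none
Why: Lewis-acid cleavage of the eight aryl methyl ethers, placed before the acid-sensitive stilbene exists; the aryl bromide is inert, and any ionisation of a benzylic C2–O bond should reclose to the thermodynamically preferred trans ring, so the configuration should hold.

Step 20
Reactants: 31 the octaphenol bromide from step 19
Product: 32 octaacetate of 31 (all eight phenols acetylated)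
Conditions: Ac2O, pyridine, DMAP (cat.), rt
Reagents that add atoms: acetic anhydride, CC(=O)OC(C)=O
Why: Exhaustive acetylation gives an air-stable compound that can be chromatographed and cross-coupled.

Step 21
Reactants: 32 octaacetate of 31; 33 4-ethenylphenyl acetate (4-acetoxystyrene)
Product: 34 nonaacetate of the target (32 with Br replaced by (E)-2-(4-acetoxyphenyl)ethenyl)
Conditions: Pd2(dba)3 (5 mol%), [HP(t-Bu)3]BF4 (12 mol%), Cy2NMe (1.5 equiv), 33 (2 equiv), dioxane, 80 °C
Reagents that add atoms: none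
Why: Mizoroki–Heck reaction; syn insertion and syn β-hydride elimination give the E-stilbene, and the bulky electron-rich phosphine should allow oxidative addition into the ortho-branched C–Br bond.

Step 22
Reactants: 34 nonaacetate of the target
Product: 35 (2R,3R)-3-(3,5-dihydroxyphenyl)-2-{(2R,3R)-3-[(2R,3R)-3-(3,5-dihydroxyphenyl)-6-hydroxy-2-(4-hydroxyphenyl)-2,3-dihydro-1-benzofuran-4-yl]-2-(4-hydroxyphenyl)-2,3-dihydro-1-benzofuran-5-yl}-4-[(E)-2-(4-hydroxyphenyl)ethenyl]-2,3-dihydro-1-benzofuran-6-ol (CNP0184803.1)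
Conditions: NaOMe (cat.), degassed MeOH/THF, 0 °C, argon; then acidic ion-exchange resin
Reagents that add atoms: none
Why: Zemplén-type transesterification removes the nine acetates under mild base, avoiding the acid that could cyclise the stilbene onto the neighbouring resorcinol ring.

**Compound list**
1 | 1-bromo-3,5-dimethoxybenzene | COc1cc(Br)cc(OC)c1 | starting material
2 | 1-(2-bromo-4,6-dimethoxyphenyl)ethan-1-one | CC(=O)c1c(Br)cc(OC)cc1OC | intermediate
3 | 1-(2-bromo-6-hydroxy-4-methoxyphenyl)ethan-1-one | CC(=O)c1c(Br)cc(OC)cc1O | intermediate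
4 | (E)-1-(2-bromo-6-hydroxy-4-methoxyphenyl)-3-(dimethylamino)prop-2-en-1-one | CN(C)/C=C/C(=O)c1c(Br)cc(OC)cc1O | intermediate
5 | 5-bromo-7-methoxy-4H-chromen-4-one | O=c1ccoc2cc(OC)cc(Br)c12 | intermediate
6 | (4-methoxyphenyl)boronic acid | COc1ccc(B(O)O)cc1 | starting material
7 | (2R)-5-bromo-7-methoxy-2-(4-methoxyphenyl)chroman-4-one | O=C1C[C@H](c2ccc(OC)cc2)Oc2cc(OC)cc(Br)c21 | intermediate
8 | (2R)-5-bromo-4,7-dimethoxy-2-(4-methoxyphenyl)-2H-chromene | COC1=C[C@H](c2ccc(OC)cc2)Oc2cc(OC)cc(Br)c21 | intermediate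
9 | methyl (2R,3R)-4-bromo-6-methoxy-2-(4-methoxyphenyl)-2,3-dihydro-1-benzofuran-3-carboxylate | Brc1cc(OC)cc2c1[C@@H](C(=O)OC)[C@H](c1ccc(OC)cc1)O2 | intermediate
10 | (2R,3R)-4-bromo-6-methoxy-2-(4-methoxyphenyl)-2,3-dihydro-1-benzofuran-3-carboxylic acid | Brc1cc(OC)cc2c1[C@@H](C(=O)O)[C@H](c1ccc(OC)cc1)O2 | intermediate
11 | (3,5-dimethoxyphenyl)magnesium bromide | COc1cc([Mg]Br)cc(OC)c1 | intermediate
12 | (3,5-dimethoxyphenyl)zinc chloride | COc1cc([Zn]Cl)cc(OC)c1 | intermediate
13 | 1,3-dioxoisoindolin-2-yl (2R,3R)-4-bromo-6-methoxy-2-(4-methoxyphenyl)-2,3-dihydro-1-benzofuran-3-carboxylate | Brc1cc(OC)cc2c1[C@@H](C(=O)ON1C(=O)c3ccccc3C1=O)[C@H](c1ccc(OC)cc1)O2 | intermediate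
14 | (2R,3R)-4-bromo-3-(3,5-dimethoxyphenyl)-6-methoxy-2-(4-methoxyphenyl)-2,3-dihydro-1-benzofuran | Brc1cc(OC)cc2c1[C@@H](c1cc(OC)cc(OC)c1)[C@H](c1ccc(OC)cc1)O2 | intermediate
15 | 6-chloro-4H-chromen-4-one | O=c1ccoc2ccc(Cl)cc12 | starting material
16 | (2R)-6-chloro-2-(4-methoxyphenyl)chroman-4-one | O=C1C[C@H](c2ccc(OC)cc2)Oc2ccc(Cl)cc21 | intermediate
17 | (2R)-6-chloro-4-methoxy-2-(4-methoxyphenyl)-2H-chromene | COC1=C[C@H](c2ccc(OC)cc2)Oc2ccc(Cl)cc21 | intermediate
18 | methyl (2R,3R)-5-chloro-2-(4-methoxyphenyl)-2,3-dihydro-1-benzofuran-3-carboxylate | Clc1ccc2c(c1)[C@@H](C(=O)OC)[C@H](c1ccc(OC)cc1)O2 | intermediate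
19 | (2R,3R)-5-chloro-2-(4-methoxyphenyl)-2,3-dihydro-1-benzofuran-3-carboxylic acid | Clc1ccc2c(c1)[C@@H](C(=O)O)[C@H](c1ccc(OC)cc1)O2 | intermediate
20 | 1,3-dioxoisoindolin-2-yl (2R,3R)-5-chloro-2-(4-methoxyphenyl)-2,3-dihydro-1-benzofuran-3-carboxylate | Clc1ccc2c(c1)[C@@H](C(=O)ON1C(=O)c3ccccc3C1=O)[C@H](c1ccc(OC)cc1)O2 | intermediate
21 | C4-aryllithium derived from 14 | [Li]c1cc(OC)cc2c1[C@@H](c1cc(OC)cc(OC)c1)[C@H](c1ccc(OC)cc1)O2 | intermediate
22 | C4-arylzinc chloride derived from 14 | Cl[Zn]c1cc(OC)cc2c1[C@@H](c1cc(OC)cc(OC)c1)[C@H](c1ccc(OC)cc1)O2 | intermediate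
23 | (2R,3R)-4-[(2R,3R)-5-chloro-2-(4-methoxyphenyl)-2,3-dihydro-1-benzofuran-3-yl]-3-(3,5-dimethoxyphenyl)-6-methoxy-2-(4-methoxyphenyl)-2,3-dihydro-1-benzofuran | Clc1ccc2c(c1)[C@@H](c1cc(OC)cc3c1[C@@H](c1cc(OC)cc(OC)c1)[C@H](c1ccc(OC)cc1)O3)[C@H](c1ccc(OC)cc1)O2 | intermediate
24 | BC-boronic acid (23 with Cl replaced by B(OH)2) | OB(O)c1ccc2c(c1)[C@@H](c1cc(OC)cc3c1[C@@H](c1cc(OC)cc(OC)c1)[C@H](c1ccc(OC)cc1)O3)[C@H](c1ccc(OC)cc1)O2 | intermediate
25 | (2R)-5-bromo-7-methoxy-2-BC-chroman-4-one | O=C1C[C@H](c2ccc3c(c2)[C@@H](c2cc(OC)cc4c2[C@@H](c2cc(OC)cc(OC)c2)[C@H](c2ccc(OC)cc2)O4)[C@H](c2ccc(OC)cc2)O3)Oc2cc(OC)cc(Br)c21 | intermediate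
26 | (2R)-5-bromo-4,7-dimethoxy-2-BC-2H-chromene | COC1=C[C@H](c2ccc3c(c2)[C@@H](c2cc(OC)cc4c2[C@@H](c2cc(OC)cc(OC)c2)[C@H](c2ccc(OC)cc2)O4)[C@H](c2ccc(OC)cc2)O3)Oc2cc(OC)cc(Br)c21 | intermediate
27 | methyl (2R,3R)-4-bromo-6-methoxy-2-BC-2,3-dihydro-1-benzofuran-3-carboxylate | Brc1cc(OC)cc2c1[C@@H](C(=O)OC)[C@H](c1ccc3c(c1)[C@@H](c1cc(OC)cc4c1[C@@H](c1cc(OC)cc(OC)c1)[C@H](c1ccc(OC)cc1)O4)[C@H](c1ccc(OC)cc1)O3)O2 | intermediate
28 | (2R,3R)-4-bromo-6-methoxy-2-BC-2,3-dihydro-1-benzofuran-3-carboxylic acid | Brc1cc(OC)cc2c1[C@@H](C(=O)O)[C@H](c1ccc3c(c1)[C@@H](c1cc(OC)cc4c1[C@@H](c1cc(OC)cc(OC)c1)[C@H](c1ccc(OC)cc1)O4)[C@H](c1ccc(OC)cc1)O3)O2 | intermediate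
29 | 1,3-dioxoisoindolin-2-yl ester of 28 | Brc1cc(OC)cc2c1[C@@H](C(=O)ON1C(=O)c3ccccc3C1=O)[C@H](c1ccc3c(c1)[C@@H](c1cc(OC)cc4c1[C@@H](c1cc(OC)cc(OC)c1)[C@H](c1ccc(OC)cc1)O4)[C@H](c1ccc(OC)cc1)O3)O2 | intermediate
30 | (2R,3R)-4-bromo-3-(3,5-dimethoxyphenyl)-6-methoxy-2-BC-2,3-dihydro-1-benzofuran | Brc1cc(OC)cc2c1[C@@H](c1cc(OC)cc(OC)c1)[C@H](c1ccc3c(c1)[C@@H](c1cc(OC)cc4c1[C@@H](c1cc(OC)cc(OC)c1)[C@H](c1ccc(OC)cc1)O4)[C@H](c1ccc(OC)cc1)O3)O2 | intermediate
31 | octaphenol bromide (30 with all eight OMe as OH; all six centres R) | Brc1cc(O)cc2c1[C@@H](c1cc(O)cc(O)c1)[C@H](c1ccc3c(c1)[C@@H](c1cc(O)cc4c1[C@@H](c1cc(O)cc(O)c1)[C@H](c1ccc(O)cc1)O4)[C@H](c1ccc(O)cc1)O3)O2 | intermediate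
32 | octaacetate of 31 | Brc1cc(OC(C)=O)cc2c1[C@@H](c1cc(OC(C)=O)cc(OC(C)=O)c1)[C@H](c1ccc3c(c1)[C@@H](c1cc(OC(C)=O)cc4c1[C@@H](c1cc(OC(C)=O)cc(OC(C)=O)c1)[C@H](c1ccc(OC(C)=O)cc1)O4)[C@H](c1ccc(OC(C)=O)cc1)O3)O2 | intermediate
33 | 4-ethenylphenyl acetate | CC(=O)Oc1ccc(C=C)cc1 | starting material
34 | nonaacetate of 35 | CC(=O)Oc1ccc(/C=C/c2cc(OC(C)=O)cc3c2[C@@H](c2cc(OC(C)=O)cc(OC(C)=O)c2)[C@H](c2ccc4c(c2)[C@@H](c2cc(OC(C)=O)cc5c2[C@@H](c2cc(OC(C)=O)cc(OC(C)=O)c2)[C@H](c2ccc(OC(C)=O)cc2)O5)[C@H](c2ccc(OC(C)=O)cc2)O4)O3)cc1 | intermediate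
35 | CNP0184803.1 (all six ring centres R, trans in each ring, E-alkene) | Oc1ccc(/C=C/c2cc(O)cc3c2[C@@H](c2cc(O)cc(O)c2)[C@H](c2ccc4c(c2)[C@@H](c2cc(O)cc5c2[C@@H](c2cc(O)cc(O)c2)[C@H](c2ccc(O)cc2)O5)[C@H](c2ccc(O)cc2)O4)O3)cc1 | target

**Count**
Total: 22 steps. Longest linear sequence: 17 steps (1–6, 8, 13–22).

**Steps most likely to fail**

Step 13. The ortho-branched arylzinc may transfer too slowly to the iron centre, so that the benzylic radical of ring B is lost to reduction or dimerisation. The fallback sets out from 9 and 19 and joins the two rings before the bulky aryl group sits on C3 of ring C. Ir/Ni metallaphotoredox decarboxylative arylation of acid 19 with bromo ester 9 (Ir[dF(CF3)ppy]2(dtbbpy)PF6, NiCl2·glyme, dtbbpy, Cs2CO3, DMF, blue light) should give methyl (2R,3R)-4-[(2R,3R)-5-chloro-2-(4-methoxyphenyl)-2,3-dihydro-1-benzofuran-3-yl]-6-methoxy-2-(4-methoxyphenyl)-2,3-dihydro-1-benzofuran-3-carboxylate F1. Saponification gives the corresponding carboxylic acid F2, and N-hydroxyphthalimide/DIC gives its 1,3-dioxoisoindolin-2-yl ester F3. Iron-catalysed coupling of this ester with 12 then places the 3,5-dimethoxyphenyl group trans on C3 of ring C, and the route is rejoined at 23.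

Step 16. The iodine(III) oxidant may attack the dimethoxylated rings, or the acid may open benzylic C–O bonds, before the enol ether is consumed. The fallback sets out from 25 and contracts the ring without oxidant or strong acid by a photochemical Wolff rearrangement. LiHMDS and 2,2,2-trifluoroethyl trifluoroacetate at −78 °C give the 3-trifluoroacetyl ketone F4, and detrifluoroacetylative diazo transfer (MsN3, Et3N, MeCN) gives the 3-diazo ketone F5. Irradiation at 350 nm in methanol moves C4a to C3 and gives the ring-contracted ketene F6, which methanol traps mainly as the cis methyl ester F7. Catalytic NaOMe in MeOH equilibrates it to the trans ester, where the route is rejoined at 27.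

Step 8. Insertion of the metal into the C4–Br bond, or dimerisation of the benzylic radical, may erode the coupling. The fallback sets out from 10 and needs neither an activated ester nor an organozinc. Ir/Ni metallaphotoredox decarboxylative arylation of the free acid with 1-iodo-3,5-dimethoxybenzene (same catalyst pair, Cs2CO3, DMF, blue light) relies on the aryl iodide engaging nickel much faster than the hindered bromide. No new compound arises (F0), and the route is rejoined at 14.

**Further compounds**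
F1 | step 13 | methyl (2R,3R)-4-[(2R,3R)-5-chloro-2-(4-methoxyphenyl)-2,3-dihydro-1-benzofuran-3-yl]-6-methoxy-2-(4-methoxyphenyl)-2,3-dihydro-1-benzofuran-3-carboxylate | Clc1ccc2c(c1)[C@@H](c1cc(OC)cc3c1[C@@H](C(=O)OC)[C@H](c1ccc(OC)cc1)O3)[C@H](c1ccc(OC)cc1)O2
F2 | step 13 | carboxylic acid of F1 | Clc1ccc2c(c1)[C@@H](c1cc(OC)cc3c1[C@@H](C(=O)O)[C@H](c1ccc(OC)cc1)O3)[C@H](c1ccc(OC)cc1)O2
F3 | step 13 | 1,3-dioxoisoindolin-2-yl ester of F2 | Clc1ccc2c(c1)[C@@H](c1cc(OC)cc3c1[C@@H](C(=O)ON1C(=O)c4ccccc4C1=O)[C@H](c1ccc(OC)cc1)O3)[C@H](c1ccc(OC)cc1)O2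
F4 | step 16 | (2R)-5-bromo-7-methoxy-2-BC-3-(trifluoroacetyl)chroman-4-one (C3 unassigned, enolised) | O=C1C(C(=O)C(F)(F)F)[C@H](c2ccc3c(c2)[C@@H](c2cc(OC)cc4c2[C@@H](c2cc(OC)cc(OC)c2)[C@H](c2ccc(OC)cc2)O4)[C@H](c2ccc(OC)cc2)O3)Oc2cc(OC)cc(Br)c21
F5 | step 16 | 5-bromo-3-diazo-7-methoxy-2-BC-chroman-4-one (C2 as in 25; descriptor 2S by priority change only) | O=C1C(=[N+]=[N-])[C@H](c2ccc3c(c2)[C@@H](c2cc(OC)cc4c2[C@@H](c2cc(OC)cc(OC)c2)[C@H](c2ccc(OC)cc2)O4)[C@H](c2ccc(OC)cc2)O3)Oc2cc(OC)cc(Br)c21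
F6 | step 16 | 4-bromo-6-methoxy-3-(oxomethylidene)-2-BC-2,3-dihydro-1-benzofuran (ketene; C2 as in 25) | Brc1cc(OC)cc2c1C(=C=O)[C@H](c1ccc3c(c1)[C@@H](c1cc(OC)cc4c1[C@@H](c1cc(OC)cc(OC)c1)[C@H](c1ccc(OC)cc1)O4)[C@H](c1ccc(OC)cc1)O3)O2
F7 | step 16 | methyl (2R,3S)-4-bromo-6-methoxy-2-BC-2,3-dihydro-1-benzofuran-3-carboxylate (cis) | Brc1cc(OC)cc2c1[C@H](C(=O)OC)[C@H](c1ccc3c(c1)[C@@H](c1cc(OC)cc4c1[C@@H](c1cc(OC)cc(OC)c1)[C@H](c1ccc(OC)cc1)O4)[C@H](c1ccc(OC)cc1)O3)O2
F0 | step 8 | none | none
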